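**Plan**
1. Retrosynthesis: the acid comes from its methyl ester. The C8–prenyl bond at the quaternary ring carbon is cut first, then the C8–CH2 bond to the side chain, then the pyran ring (O1–C2 and C4–C4a), which leads back to 2,4,6-trihydroxybenzophenone. The side chain is cut at its Cα–allyl bond and at the trisubstituted C=C.
2. Enabling feature: the pyran oxygen sits on C8a, next to the quaternary C8 and para to the benzoyl-bearing C6. In the twofold-symmetric triphenol this oxygen is the one hydroxyl not hydrogen-bonded to the ketone, and its two ortho carbons are equivalent.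
3. Forward: ring B (the pyran) is fused onto the still aromatic ring A (steps 1–2), then C8 is brominated and the phenols acetylated (steps 3–4). The side chain is built separately (steps 5–9) and joined at C8 (step 10). The acetates are removed (step 11), ring A is dearomatised by C8 prenylation (step 12) and the ester is hydrolysed (step 13).
4. Stereochemistry: the side-chain centre (5R in the target) comes from an Evans alkylation on (S)-4-benzyloxazolidinone, and the E enoate from cross-metathesis. The quaternary C8 (S) comes from a ligand-controlled palladium prenylation; its C8 epimer is a diastereomer and separable.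

Key step: step 2

Remark: ring positions follow chromene numbering (O1, C2, C3, C4, C4a, C5 to C8, C8a; C8 is the quaternary ring carbon, C8a carries the pyran oxygen). The target and its ester are written as the 7-hydroxy-5-oxo enol of the given SMILES; the other enol forms of the triketone are tautomers of the same compound.

**Step 1**
Reactants: 1 2,4,6-trihydroxybenzophenone; 2 3-chloro-3-methylbut-1-yne
Product: 3 [2,6-dihydroxy-4-(2-methylbut-3-yn-2-yloxy)phenyl](phenyl)methanone
Conditions: CuCl2·2H2O (cat.), DBU, MeCN, 0 °C to rt
Reagents that add atoms: none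
Why: Copper-catalysed propargylic substitution of a tertiary propargyl chloride by a phenoxide (via a copper acetylide/allenylidene) should etherify only the 4-OH, because it is the most acidic hydroxyl and the only one not held in a hydrogen bond to the benzoyl carbonyl.

**Step 2**
Reactants: 3 [2,6-dihydroxy-4-(2-methylbut-3-yn-2-yloxy)phenyl](phenyl)methanone
Product: 7 (5,7-dihydroxy-2,2-dimethyl-2H-chromen-6-yl)(phenyl)methanone, via allenyl cyclohexadienone 4 (not isolated), via ortho-allenyl phenol 5 (not isolated), via ortho-quinone methide 6 (not isolated)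
Conditions: o-xylene, 140 °C, argon
Reagents that add atoms: none
Why: Heating triggers the aryl propargyl Claisen [3,3] shift of the ether into either of the two equivalent ortho carbons to give allenyl dienone 4, which enolises to allenyl phenol 5; a 1,5-hydrogen shift from the newly freed phenolic O–H to the central allene carbon gives the Z-configured ortho-quinone methide 6 (a 1-oxatriene), and thermal disrotatory oxa-6π electrocyclisation then forms the O1–C2 bond. The closest known reaction type is the thermal conversion of aryl 1,1-dimethylpropargyl ethers into 2,2-dimethyl-2H-chromenes. Ring B is thus closed as a six-membered pyran by 6π electrocyclisation of the oxatriene, after the C4a–C4 bond has been made in the sigmatropic step. No stereocentre is created, since the sp3 carbon of 4 is lost on enolisation and C2 carries two methyl groups. The selectivity needed is regiochemical (pyran oxygen para to the benzoyl carbon, the remaining ring C–H between that oxygen and a hydroxyl); it is secured because the ether sits on the only non-chelated oxygen of a symmetric arene, so both ortho termini are identical, and because the other hydroxyl flanking the allene is tied up in a hydrogen bond to the benzoyl C=O and should not deliver its hydrogen to the allene. The gem-dimethyl group lowers the temperature required, and the neutral medium avoids the base-promoted benzofuran pathway.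

**Step 3**
Reactants: 7 (5,7-dihydroxy-2,2-dimethyl-2H-chromen-6-yl)(phenyl)methanone
Product: 8 (8-bromo-5,7-dihydroxy-2,2-dimethyl-2H-chromen-6-yl)(phenyl)methanone
Conditions: NBS (1.0 equiv), CH2Cl2, −78 to −40 °C, dark
Reagents that add atoms: N-bromosuccinimide, O=C1CCC(=O)N1Br
Why: Electrophilic aromatic bromination with one equivalent of NBS at low temperature should go to C8, the single ring C–H, which is activated by the flanking 7-OH, the para 5-OH and the pyran oxygen and therefore reacts ahead of the C3=C4 alkene.

**Step 4**
Reactants: 8 (8-bromo-5,7-dihydroxy-2,2-dimethyl-2H-chromen-6-yl)(phenyl)methanone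
Product: 9 6-benzoyl-8-bromo-2,2-dimethyl-2H-chromene-5,7-diyl diacetate
Conditions: Ac2O, pyridine, DMAP (cat.), 0 °C to rt
Reagents that add atoms: acetic anhydride, CC(=O)OC(C)=O
Why: DMAP-catalysed O-acetylation masks both acidic phenols so that they cannot protonate the alkylzinc reagent of step 10, and acetates are chosen because they are later removed by basic methanolysis, which spares the acid-sensitive isopropenyl group and the chromene.

**Step 5**
Reactants: 10 (4S)-4-benzyl-1,3-oxazolidin-2-one; 11 3-methylbut-2-enoyl chloride
Product: 13 (4S)-4-benzyl-3-(3-methylbut-2-enoyl)-1,3-oxazolidin-2-one, via lithium oxazolidinide 12 (not isolated)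
Conditions: n-BuLi, THF, −78 °C; then 11, −78 to 0 °C
Reagents that add atoms: n-butyllithium, [Li]CCCC (its lithium is held only in 12)
Why: N-Acylation of a lithiated Evans oxazolidinone by an acid chloride is a standard way to attach the auxiliary, and the enoyl chloride is too hindered at its β-carbon for conjugate addition to compete.

**Step 6**
Reactants: 13 (4S)-4-benzyl-3-(3-methylbut-2-enoyl)-1,3-oxazolidin-2-one; 14 allyl iodide
Product: 16 (4S)-4-benzyl-3-[(2S)-2-(prop-1-en-2-yl)pent-4-enoyl]-1,3-oxazolidin-2-one, via sodium dienolate 15 (not isolated)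
Conditions: NaN(SiMe3)2, THF, −78 °C; then 14, −78 to −40 °C
Reagents that add atoms: sodium bis(trimethylsilyl)amide, [Na+].C[Si](C)(C)[N-][Si](C)(C)C (its sodium is held only in 15)
Why: Deconjugative Evans alkylation: γ-deprotonation gives the chelated Z(O) sodium dienolate 15, which is alkylated at Cα on the face opposite the benzyl group, so the new stereocentre is formed as 2S (the arrangement that becomes 5R in the target) and the alkene moves out of conjugation to give the isopropenyl group.

**Step 7**
Reactants: 16 (4S)-4-benzyl-3-[(2S)-2-(prop-1-en-2-yl)pent-4-enoyl]-1,3-oxazolidin-2-one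
Product: 17 (2S)-2-(prop-1-en-2-yl)pent-4-en-1-ol
Conditions: LiBH4, MeOH (1 equiv), Et2O, 0 °C
Reagents that add atoms: none
Why: LiBH4 reduces the exocyclic imide carbonyl of an N-acyl oxazolidinone to the primary alcohol with release of the auxiliary, and once the carbonyl is gone the allylic stereocentre can no longer epimerise.

**Step 8**
Reactants: 17 (2S)-2-(prop-1-en-2-yl)pent-4-en-1-ol; 18 methyl methacrylate
Product: 19 methyl (2E,5S)-5-(hydroxymethyl)-2,6-dimethylhepta-2,6-dienoate
Conditions: 18 (excess), second-generation Hoveyda–Grubbs catalyst RuCl2(H2IMes)(=CH-C6H4-2-O-i-Pr) (H2IMes = 1,3-dimesitylimidazolidin-2-ylidene; 5 mol %), CH2Cl2, 40 °C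
Reagents that add atoms: none
Why: Olefin cross-metathesis of the unhindered monosubstituted alkene with excess methyl methacrylate gives the trisubstituted enoate as the thermodynamically favoured E isomer, while the 1,1-disubstituted isopropenyl alkene is too hindered to engage and ring closure between the two alkenes of 17 would require a cyclobutene.

**Step 9**
Reactants: 19 methyl (2E,5S)-5-(hydroxymethyl)-2,6-dimethylhepta-2,6-dienoate
Product: 20 methyl (2E,5S)-5-(iodomethyl)-2,6-dimethylhepta-2,6-dienoate
Conditions: I2, PPh3, imidazole, CH2Cl2, 0 °C to rt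
Reagents that add atoms: iodine, II
Why: Appel-type iodination converts the primary alcohol into the iodide by SN2 displacement of an alkoxyphosphonium ion under near-neutral conditions, leaving the adjacent stereocentre and the enoate untouched.

**Step 10**
Reactants: 20 methyl (2E,5S)-5-(iodomethyl)-2,6-dimethylhepta-2,6-dienoate; 9 6-benzoyl-8-bromo-2,2-dimethyl-2H-chromene-5,7-diyl diacetate
Product: 22 methyl (2E,5R)-5-{[5,7-bis(acetyloxy)-6-benzoyl-2,2-dimethyl-2H-chromen-8-yl]methyl}-2,6-dimethylhepta-2,6-dienoate, via alkylzinc iodide 21 (not isolated)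
Conditions: Zn dust (activated with BrCH2CH2Br and Me3SiCl), THF, 35 °C; then 9, Pd(OAc)2 (5 mol %), SPhos (10 mol %), THF, 50 °C
Reagents that add atoms: zinc, [Zn] (held only in 21)
Why: Direct insertion of activated zinc into the primary C–I bond tolerates the ester and gives alkylzinc iodide 21, whose Negishi sp2–sp3 coupling with the doubly ortho-substituted bromide is driven by the bulky, electron-rich biarylphosphine SPhos (fast oxidative addition, reductive elimination ahead of β-hydride elimination); the stereocentre is β to zinc and is not touched.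

**Step 11**
Reactants: 22 methyl (2E,5R)-5-{[5,7-bis(acetyloxy)-6-benzoyl-2,2-dimethyl-2H-chromen-8-yl]methyl}-2,6-dimethylhepta-2,6-dienoate
Product: 23 methyl (2E,5R)-5-[(6-benzoyl-5,7-dihydroxy-2,2-dimethyl-2H-chromen-8-yl)methyl]-2,6-dimethylhepta-2,6-dienoate
Conditions: K2CO3, MeOH, 0 °C to rt, argon; mildly acidic work-up
Reagents that add atoms: none
Why: Base-mediated methanolysis cleaves the two aryl acetates far faster than any other group can react, the methyl ester merely exchanging with the solvent, and liberates the acylphloroglucinol needed for dearomatisation.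

**Step 12**
Reactants: 23 methyl (2E,5R)-5-[(6-benzoyl-5,7-dihydroxy-2,2-dimethyl-2H-chromen-8-yl)methyl]-2,6-dimethylhepta-2,6-dienoate; 24 3-methylbut-2-en-1-yl acetate
Product: 25 methyl (2E,5R)-5-{[(8S)-6-benzoyl-7-hydroxy-2,2-dimethyl-8-(3-methylbut-2-en-1-yl)-5-oxo-5,8-dihydro-2H-chromen-8-yl]methyl}-2,6-dimethylhepta-2,6-dienoate
Conditions: Pd2(dba)3·CHCl3 (2.5 mol %), (1R,2R)-N,N′-bis[2-(diphenylphosphino)benzoyl]cyclohexane-1,2-diamine (7.5 mol %; its antipode if the other epimer predominates), Cs2CO3, THF, 0 °C to rt; acidic work-up, chromatographic removal of the C8 epimer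
Reagents that add atoms: none
Why: Proposed new method: the cesium salt of 23 is a soft, delocalised nucleophile that should attack the less hindered CH2 terminus of the cationic (η3-1,1-dimethylallyl)palladium complex from outside the metal, and should do so through C8, the only alkyl-bearing ring carbon lying between two oxygen-bearing carbons, giving the dearomatised 8,8-dialkyl dienone (O-prenyl ethers that form are re-ionised by zerovalent palladium and drain to the C-alkylated product, and attack through the tertiary terminus would join two quaternary carbons); the chiral pocket of the bisphosphine ligand is meant to select the ring face so that C8 becomes S, the matched ligand antipode being settled by running both, and because the side-chain centre is already fixed the 8R product is a diastereomer removable by chromatography; the closest known reaction types are the palladium-catalysed asymmetric allylic dearomatisation of phenols and naphthols (Tsuji–Trost) and the base-mediated dearomative prenylation of acylphloroglucinols.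

**Step 13**
Reactants: 25 methyl (2E,5R)-5-{[(8S)-6-benzoyl-7-hydroxy-2,2-dimethyl-8-(3-methylbut-2-en-1-yl)-5-oxo-5,8-dihydro-2H-chromen-8-yl]methyl}-2,6-dimethylhepta-2,6-dienoate
Product: 26 (2E,5R)-5-{[(8S)-6-benzoyl-7-hydroxy-2,2-dimethyl-8-(3-methylbut-2-en-1-yl)-5-oxo-5,8-dihydro-2H-chromen-8-yl]methyl}-2,6-dimethylhepta-2,6-dienoic acid
Conditions: LiOH·H2O, THF/MeOH/H2O, rt to 40 °C; then 1 M HCl to pH 3
Reagents that add atoms: lithium hydroxide, [Li+].[OH-] (its oxygen becomes the carboxyl OH)
Why: Saponification of the methyl ester with LiOH followed by acidification gives the acid; the β-triketone is carried as its delocalised enolate, which protects the core from retro-Claisen or conjugate attack, and neither the quaternary C8 nor the non-enolisable side-chain centre can epimerise.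

**Compound list**
1 | 2,4,6-trihydroxybenzophenone | O=C(c1ccccc1)c1c(O)cc(O)cc1O | starting material
2 | 3-chloro-3-methylbut-1-yne | CC(C)(Cl)C#C | starting material
3 | [2,6-dihydroxy-4-(2-methylbut-3-yn-2-yloxy)phenyl](phenyl)methanone | C#CC(C)(C)Oc1cc(O)c(C(=O)c2ccccc2)c(O)c1 | intermediate
4 | 4-benzoyl-3,5-dihydroxy-6-(3-methylbuta-1,2-dien-1-yl)cyclohexa-2,4-dien-1-one (racemic, transient) | CC(C)=C=CC1C(=O)C=C(O)C(C(=O)c2ccccc2)=C1O | intermediate
5 | [2,4,6-trihydroxy-3-(3-methylbuta-1,2-dien-1-yl)phenyl](phenyl)methanone | CC(C)=C=Cc1c(O)cc(O)c(C(=O)c2ccccc2)c1O | intermediate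
6 | (6Z)-4-benzoyl-3,5-dihydroxy-6-(3-methylbut-2-en-1-ylidene)cyclohexa-2,4-dien-1-one | CC(C)=C/C=C1\C(=O)C=C(O)C(C(=O)c2ccccc2)=C1O | intermediate
7 | (5,7-dihydroxy-2,2-dimethyl-2H-chromen-6-yl)(phenyl)methanone | O=C(c1ccccc1)c1c(O)cc2OC(C)(C)C=Cc2c1O | intermediate
8 | (8-bromo-5,7-dihydroxy-2,2-dimethyl-2H-chromen-6-yl)(phenyl)methanone | O=C(c1ccccc1)c1c(O)c(Br)c2OC(C)(C)C=Cc2c1O | intermediate
9 | 6-benzoyl-8-bromo-2,2-dimethyl-2H-chromene-5,7-diyl diacetate | CC(=O)Oc1c(Br)c2OC(C)(C)C=Cc2c(OC(C)=O)c1C(=O)c1ccccc1 | intermediate
10 | (4S)-4-benzyl-1,3-oxazolidin-2-one | O=C1N[C@@H](Cc2ccccc2)CO1 | starting material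
11 | 3-methylbut-2-enoyl chloride | CC(C)=CC(=O)Cl | starting material
12 | lithium salt of (4S)-4-benzyl-1,3-oxazolidin-2-one | [Li+].O=C1[N-][C@@H](Cc2ccccc2)CO1 | intermediate
13 | (4S)-4-benzyl-3-(3-methylbut-2-enoyl)-1,3-oxazolidin-2-one | CC(C)=CC(=O)N1C(=O)OC[C@@H]1Cc1ccccc1 | intermediate
14 | allyl iodide (3-iodoprop-1-ene) | C=CCI | starting material
15 | sodium (1Z)-1-[(4S)-4-benzyl-2-oxo-1,3-oxazolidin-3-yl]-3-methylbuta-1,3-dien-1-olate | [Na+].C=C(C)/C=C(\[O-])N1C(=O)OC[C@@H]1Cc1ccccc1 | intermediate
16 | (4S)-4-benzyl-3-[(2S)-2-(prop-1-en-2-yl)pent-4-enoyl]-1,3-oxazolidin-2-one | C=C(C)[C@H](CC=C)C(=O)N1C(=O)OC[C@@H]1Cc1ccccc1 | intermediate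
17 | (2S)-2-(prop-1-en-2-yl)pent-4-en-1-ol | C=C(C)[C@H](CC=C)CO | intermediate
18 | methyl methacrylate | C=C(C)C(=O)OC | starting material
19 | methyl (2E,5S)-5-(hydroxymethyl)-2,6-dimethylhepta-2,6-dienoate | C=C(C)[C@H](C/C=C(\C)C(=O)OC)CO | intermediate
20 | methyl (2E,5S)-5-(iodomethyl)-2,6-dimethylhepta-2,6-dienoate | C=C(C)[C@H](C/C=C(\C)C(=O)OC)CI | intermediate
21 | [(2S,4E)-6-methoxy-5-methyl-6-oxo-2-(prop-1-en-2-yl)hex-4-en-1-yl]zinc iodide | C=C(C)[C@H](C/C=C(\C)C(=O)OC)C[Zn]I | intermediate
22 | methyl (2E,5R)-5-{[5,7-bis(acetyloxy)-6-benzoyl-2,2-dimethyl-2H-chromen-8-yl]methyl}-2,6-dimethylhepta-2,6-dienoate | C=C(C)[C@H](C/C=C(\C)C(=O)OC)Cc1c(OC(C)=O)c(C(=O)c2ccccc2)c(OC(C)=O)c2C=CC(C)(C)Oc12 | intermediate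
23 | methyl (2E,5R)-5-[(6-benzoyl-5,7-dihydroxy-2,2-dimethyl-2H-chromen-8-yl)methyl]-2,6-dimethylhepta-2,6-dienoate | C=C(C)[C@H](C/C=C(\C)C(=O)OC)Cc1c(O)c(C(=O)c2ccccc2)c(O)c2C=CC(C)(C)Oc12 | intermediate
24 | 3-methylbut-2-en-1-yl acetate (prenyl acetate) | CC(C)=CCOC(C)=O | starting material
25 | methyl (2E,5R)-5-{[(8S)-6-benzoyl-7-hydroxy-2,2-dimethyl-8-(3-methylbut-2-en-1-yl)-5-oxo-5,8-dihydro-2H-chromen-8-yl]methyl}-2,6-dimethylhepta-2,6-dienoate | C=C(C)[C@H](C/C=C(\C)C(=O)OC)C[C@@]1(CC=C(C)C)C(O)=C(C(=O)c2ccccc2)C(=O)C2=C1OC(C)(C)C=C2 | intermediate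
26 | (2E,5R)-5-{[(8S)-6-benzoyl-7-hydroxy-2,2-dimethyl-8-(3-methylbut-2-en-1-yl)-5-oxo-5,8-dihydro-2H-chromen-8-yl]methyl}-2,6-dimethylhepta-2,6-dienoic acid (CNP0333091.1) | C=C(C)[C@H](C/C=C(\C)C(=O)O)C[C@@]1(CC=C(C)C)C(O)=C(C(=O)c2ccccc2)C(=O)C2=C1OC(C)(C)C=C2 | target

**Totals**
Total step count: 13.
Longest linear sequence: 9 steps (steps 5 to 13, from 10 and 11 to 26). The arene branch (steps 1 to 4) joins at step 10.

**Steps most likely to fail**

Step 12 (bears the label). The ligand may discriminate poorly between the two faces at C8. The ambident anion may also be alkylated through oxygen, through C4a or through the tertiary allyl terminus. The fallback uses known chemistry and sets out from 23: deprotonation with LiN(SiMe3)2 in THF at −78 °C and addition of prenyl bromide with warming to 0 °C, the established base-mediated dearomative C-prenylation of acylphloroglucinol salts by direct SN2 alkylation. This should give 25 together with its C8 epimer, methyl (2E,5R)-5-{[(8R)-6-benzoyl-7-hydroxy-2,2-dimethyl-8-(3-methylbut-2-en-1-yl)-5-oxo-5,8-dihydro-2H-chromen-8-yl]methyl}-2,6-dimethylhepta-2,6-dienoate F1. The two are diastereomers and would be separated by preparative HPLC, so stereochemical purity then rests on separation rather than catalyst control. The route is rejoined at 25.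

Step 10. Oxidative addition at the doubly ortho-substituted bromide may be slow. The alkylpalladium intermediate has an allylic β-hydrogen and may undergo β-hydride elimination, and the alkylzinc may be lost to protonolysis. The fallback sets out from 9 and 20 and avoids both the preformed organozinc and the alkylpalladium species. It is a nickel-catalysed reductive cross-electrophile coupling: NiBr2(MeOCH2CH2OMe), 4,4′-di-tert-butyl-2,2′-bipyridine, Zn dust, NaI, N,N-dimethylacetamide, 60 °C. An alkyl radical generated from 20 is captured by an arylnickel species formed from 9. It returns to the route at 22 and makes no compound outside the list (F0).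

Step 2. At 140 °C proton exchange between the phenolic oxygens of the quinone methide, or reversible opening of the pyran, may lead to closure through the chelated hydroxyl and erode the regiochemistry. Thermal decomposition of the polyphenol is also possible. The fallback sets out from 3 and replaces the thermal cascade by a 6-endo-dig hydroarylation catalysed by (Ph3P)AuNTf2 in CH2Cl2 at rt. The gold-activated alkyne is attacked by the ortho carbon and the aryl O–C(CH3)2 bond is never broken, so the pyran oxygen is necessarily the para oxygen. It returns to the route at 7 and makes no compound outside the list (F0).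

**Further compounds**
F1 | step 12 | methyl (2E,5R)-5-{[(8R)-6-benzoyl-7-hydroxy-2,2-dimethyl-8-(3-methylbut-2-en-1-yl)-5-oxo-5,8-dihydro-2H-chromen-8-yl]methyl}-2,6-dimethylhepta-2,6-dienoate | C=C(C)[C@H](C/C=C(\C)C(=O)OC)C[C@]1(CC=C(C)C)C(O)=C(C(=O)c2ccccc2)C(=O)C2=C1OC(C)(C)C=C2
F0 | step 10 | none | none
F0 | step 2 | none | none
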